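## Structural features

The target is an unsymmetrical lignan dimer: an olivil-type tetrahydrofuran and a cycloolivil-type tetralin joined by a biaryl bond between two guaiacyl rings (ring C and ring D), each with its free phenol ortho to that bond. In the tetrahydrofuran (O1, C2 to C5), ring C sits on C2, a CH2OH on C3, and C4 carries a tertiary hydroxyl and the isovanillyl group (ring A, 3-hydroxy-4-methoxybenzyl). C2 (S), C3 (R) and C4 (S) are contiguous, with the aryl group trans to the CH2OH and the CH2OH cis to the benzyl group. In the tetralin (C1' to C4', fused to ring F, 7'-hydroxy-6'-methoxy), ring D sits on the doubly benzylic C1', a CH2OH on C2', and C3' carries a tertiary hydroxyl and a CH2OH; C1', C2' and C3' (all S) are contiguous and their carbon substituents are mutually trans. The fragile point is the benzylic C2–O1 bond para to the oxygen of ring C: acid ionises it, ring A can then close a second tetralin, and the bond is also open to hydrogenolysis. The real difficulty is twofold: each half has a fully substituted carbinol next to a CH stereocentre, and two nearly identical halves must end as different rings although their attachment points on the biaryl are chemically equivalent. The feature exploited is that C3' (OH, CH2OH, C4'H2 to ring F) and C2' (H, CH2OH) are C2 and C3 of an α-benzylated L-malic acid with both carboxyls at the alcohol level, so C1' need only be added as the aldehyde carbon of ring D. C4/C3 of the tetrahydrofuran show the same malate pattern, with C2 as the aldehyde carbon of ring C and the same (S)-malate centre and sense of addition.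

## Logic of the disconnections

30 from 29. The four phenolic O–CH2Ph bonds are cut last. Free phenols would not survive amide bases, hydride or cation chemistry, and benzyl is the one group that endures all three. The skeleton is not simplified. The forward demand is a hydrogenolysis that stops before the benzylic C2–O1 bond.

29 from 28. The O1–C2 bond is cut, leaving a benzylic alcohol and a primary alcohol on C5. This removes the ring and makes the C2 configuration irrelevant, because it is set on closure, trans to the C3 substituent. The forward step must let oxygen capture the benzylic cation before ring A does (weak acid, kinetic control). It must come after the tetralin is made, since this ring would not survive the stronger acid used there.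

28 from 27, and 27 from 24 plus 19. After adjusting oxidation levels (CH2OH back to ester and lactone), the C2–C3 bond and the lactone C–O bond are cut. The tetrahydrofuran half is thereby reduced to a malate and an aryl aldehyde. The forward aldol must add anti to the alkoxide-bearing centre. The aldehyde partner must offer neither a primary OH nor a reactive ester, hence the pivalates of 19, which the same hydride that reduces 27 also removes.

19 from 18, and 18 from 16. The pivalates are removed on paper, then the C1'–C8a' bond is cut (Friedel–Crafts) and the aldehyde is traced to its acetal. The carbocycle becomes an acyclic tetraol whose C1' configuration does not matter. The forward step needs acid strong enough to carry the first-formed cyclic ether on to the carbocycle, with attack para to the methoxy group of ring F. It is run while no tetrahydrofuran of the other half exists.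

16 from 15, and 15 from 7 plus 12. This is the key disconnection. After returning the two CH2OH groups to lactone and ester, the C1'–C2' bond and the lactone C–O bond are cut. Three contiguous stereocentres collapse to the single centre of 7. The forward step needs facial control at C2' and a biaryl with one free aldehyde only.

7 from 6, 6 from 2 plus 4; 24 from 23, 23 from 2 plus 21; 2 from 1; 4 from 3; 21 from 20. The C3'–C4' bond (and the C4–benzyl bond of the other half) is cut. Both quaternary carbinols then come from one acetal, 2, and two benzylic bromides. The forward alkylation must proceed with retention, which the acetal centre of 2 provides.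

12 from 9 plus 10 (through 11), 9 and 10 from 8. The biaryl bond is cut between two copies of one bromide, one of them masked as an acetal. This gives the mono-protected dialdehyde without a statistical protection. The forward demand is an ordinary cross-coupling of two singly ortho-substituted partners.

## Other disconnections considered

Alternative 1: The cut is C1'–C8a', made at the very end. The target, as its ring A acetate A1, is traced to a dimer of two olivil-type tetrahydrofurans, A2, which differ only in the benzyl group (vanillyl on one ring, O-acetylisovanillyl on the other). In the forward step acid would ionise the benzylic C–O bond of the vanillyl-bearing ring, and the vanillyl ring would attack para to its methoxy group to give A1.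
- In favour: both halves of A2 could be built by the same reactions, perhaps in two directions at once on a symmetrical dialdehyde. No mono-protection of the biaryl would be needed, and on step count this plan would be the equal or the better of the chosen one. C1' corrects itself exactly as in the chosen plan (equal).
- Against: rings C and D are constitutionally equivalent, so both benzylic ethers ionise at like rates. All the selectivity lies in the nucleophile, vanillyl (para to OMe) against acetylated isovanillyl (para to OAc only). That gap is real, but the ring to be kept would open and re-close throughout the reaction, with the risk of slow leakage to a bis-tetralin. The single acetate would also have to be carried from the isovanillyl building block through every enolate and hydride step, or be introduced through an orthogonal group.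
- Comparison: structurally this plan does not make the tertiary carbinols; A2 still needs something like the malate aldol twice. Mechanistically it uses the same cation, but chemoselectively between two live sites, whereas the chosen plan uses it sequentially with no tetrahydrofuran present when strong acid is applied.

Alternative 2: The cut is the bond from C4 to the benzylic carbon of ring A. The olivil half is traced to the bicyclic diether A3 and this to the tetrahydrofuran-4-one A4. In the forward step irradiation of A4 would lead to abstraction of a benzylic hydrogen from the ether CH2 on the C3 arm by the excited ketone, and radical coupling would give the cis-fused A3 with its tertiary hydroxyl. Reductive cleavage of the ring A benzylic C–O bond would then release the benzyl group and the C3 CH2OH.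
- In favour: the tertiary alcohol and the C4–benzyl bond form in one step without base. The cis ring fusion enforces the C3/C4 relationship geometrically, which on that point is better than chelate-controlled facial selection. The tetrahydrofuran exists before the benzyl group does, so its closure never competes with ring A (equal or better). The bond to be cleaved is para to OMe while the one to be kept is para to OAc, a sensible electronic distinction.
- Against: the ketone is surrounded by three electron-rich arenes and a biaryl chromophore, so competitive absorption, electron-transfer quenching and α-cleavage next to the ring oxygen are all plausible. C3 of A4 is α to the ketone and, with C2, would have to be made and kept enantiopure by a separate asymmetric sequence. The tetralin half would still have to be built afterwards from the ester on ring D, under acid, with an acid-labile ether already present.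
- Comparison: mechanistically a radical pair replaces an ionic chelate. In step count A4 alone should cost about as much as the whole tetrahydrofuran half of the chosen plan.

Alternative 3: The cut is C2'–C3'. The tetralin ester A5 is traced to the α-bromo ester A6, which carries the benzyloxymethyl ketone on the ring F side chain. In the forward step SmI2 would reduce the C–Br bond, and the ester enolate, held by trivalent samarium, would add to the ketone and close the six-membered ring.
- In favour: the enolate is planar, so the configuration at the bromide is irrelevant. A samarium chelate should place OH and ester cis, which is what the target needs, with the ester trans to the C1' aryl group. The closure is a C–C bond formation under neutral reducing conditions, so it would tolerate an existing tetrahydrofuran and allow either order of the two halves; on that point it is better than the chosen plan.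
- Against: everything is relayed from C1', a diarylmethine with two similar electron-rich aryl groups, which would have to be made enantiopure beforehand. α-Benzyloxy ketones are themselves reduced by SmI2 with loss of the alkoxy group. The ketone is flanked by a benzylic CH2 that can protonate the enolate. A6 needs a long preparation.
- Comparison: structurally the tertiary carbinol would rest on 1,3-induction through a ring transition state, where the chosen plan takes it from the chiral pool. In step count this plan is longer, and the tetrahydrofuran half would still need its own solution.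

Key step: step 8

Remarks:
- Locants and abbreviations are those used above (O1, C2–C5; C1'–C8a'; rings A, C, D, F); Bn = benzyl, Piv = pivaloyl.
- The configurations of the key-step pair agree with the target: 7 is (S), which is what L-malic acid gives with retention, and 15 carries C2' and C3' as in 30.
- Two design points go beyond the bare disconnection. The dioxolane of 12 cannot outlast the acid of step 10 and is cleaved there on purpose. The aldehyde partner of the second aldol is capped as the dipivalate 19.
- The facial bias of the two dioxolanone alkylations is steric (tert-butyl group) and does not depend on the counter-ion. The dilithium dianion serves the smaller batch (step 3) and the more reactive disodium dianion the larger one (step 13).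
- Assumption: the benzyl ethers 3 and 20 are taken as commercial (each is one borohydride reduction away from O-benzylvanillin or O-benzylisovanillin).

## Steps

Step 1
Reactants: 1 L-malic acid
Product: 2 2-[(2S,4S)-2-tert-butyl-5-oxo-1,3-dioxolan-4-yl]acetic acid
Conditions: tBuCHO, TsOH·H2O (cat.), H2SO4 (cat.), pentane, reflux, Dean–Stark; recrystallisation
Reagents that add atoms: pivalaldehyde, CC(C)(C)C=O
Why: Acid-catalysed acetalisation engages the α-hydroxy acid function as the five-membered dioxolanone; the cis isomer (tert-butyl and CH2CO2H on one face) should predominate and is purified by crystallisation, so the new acetal centre (S) stores the chirality of C2 of 1 (first stage of Seebach self-regeneration of stereocentres).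

Step 2
Reactants: 3 4-(benzyloxy)-3-methoxybenzyl alcohol
Product: 4 4-(benzyloxy)-3-methoxybenzyl bromide
Conditions: PBr3, Et2O, 0 °C; used at once
Reagents that add atoms: phosphorus tribromide, BrP(Br)Br
Why: Standard conversion of an electron-rich benzylic alcohol into its bromide through the phosphite ester; the labile bromide is not stored.

Step 3
Reactants: 2 2-[(2S,4S)-2-tert-butyl-5-oxo-1,3-dioxolan-4-yl]acetic acid; 4 4-(benzyloxy)-3-methoxybenzyl bromide
Product: 6 2-[(2S,4S)-4-[4-(benzyloxy)-3-methoxybenzyl]-2-tert-butyl-5-oxo-1,3-dioxolan-4-yl]acetic acid, via dilithium enolate carboxylate 5 (not isolated)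
Conditions: LiN(SiMe3)2 (2.1 equiv), THF, −78 °C; then 4, −78 → −20 °C; aq. HCl
Reagents that add atoms: none
Why: Two equivalents of base give the carboxylate–enolate 5, whose trigonal ring carbon is benzylated on the face anti to the tert-butyl group, so the benzyl group takes the place of the former hydrogen (overall retention, S); this is the Seebach dioxolanone alkylation.

Step 4
Reactants: 6 2-[(2S,4S)-4-[4-(benzyloxy)-3-methoxybenzyl]-2-tert-butyl-5-oxo-1,3-dioxolan-4-yl]acetic acid
Product: 7 dimethyl (S)-2-[4-(benzyloxy)-3-methoxybenzyl]-2-hydroxybutanedioate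
Conditions: H2SO4 (cat.), MeOH, reflux
Reagents that add atoms: methanol, CO
Why: Acid-catalysed methanolysis opens the acylal-type ring with loss of pivalaldehyde, and Fischer esterification converts the unhindered side-chain acid; the quaternary carbinol cannot epimerise.

Step 5
Reactants: 8 5-bromovanillin
Product: 9 4-(benzyloxy)-3-bromo-5-methoxybenzaldehyde
Conditions: BnBr, K2CO3, DMF, 60 °C
Reagents that add atoms: benzyl bromide, BrCc1ccccc1
Why: Williamson etherification of the phenol; the aldehyde and the aryl bromide are inert.

Step 6
Reactants: 9 4-(benzyloxy)-3-bromo-5-methoxybenzaldehyde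
Product: 10 2-[4-(benzyloxy)-3-bromo-5-methoxyphenyl]-1,3-dioxolane
Conditions: HOCH2CH2OH, TsOH·H2O (cat.), toluene, reflux, Dean–Stark
Reagents that add atoms: ethylene glycol, OCCO
Why: Acetalisation driven by azeotropic removal of water gives a mask that is stable to the palladium coupling, to amide bases and to hydride.

Step 7
Reactants: 10 2-[4-(benzyloxy)-3-bromo-5-methoxyphenyl]-1,3-dioxolane; 9 4-(benzyloxy)-3-bromo-5-methoxybenzaldehyde
Product: 12 2',6-bis(benzyloxy)-5'-(1,3-dioxolan-2-yl)-3',5-dimethoxybiphenyl-3-carbaldehyde, via pinacol boronate 11 (not isolated)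
Conditions: B2pin2, KOAc, PdCl2(dppf) (3 mol%), 1,4-dioxane, 90 °C; then 9, aq. K2CO3, 90 °C
Reagents that add atoms: bis(pinacolato)diboron, CC1(C)OB(OC1(C)C)B1OC(C)(C)C(C)(C)O1 (its boron unit is carried in 11 only)
Why: Miyaura borylation of 10 followed in the same pot by Suzuki–Miyaura coupling with 9, whose C–Br bond para to the formyl group adds readily to zerovalent palladium; each ring has only one ortho substituent, and acetal and aldehyde tolerate the carbonate base, so the dialdehyde comes out with one carbonyl masked and no statistical step.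

Step 8
Reactants: 7 dimethyl (S)-2-[4-(benzyloxy)-3-methoxybenzyl]-2-hydroxybutanedioate; 12 2',6-bis(benzyloxy)-5'-(1,3-dioxolan-2-yl)-3',5-dimethoxybiphenyl-3-carbaldehyde
Product: 15 methyl (2S,3R,4S)-2-[2',6-bis(benzyloxy)-5'-(1,3-dioxolan-2-yl)-3',5-dimethoxybiphenyl-3-yl]-4-[4-(benzyloxy)-3-methoxybenzyl]-4-hydroxy-5-oxooxolane-3-carboxylate, via dilithium alkoxide enolate 13 (not isolated), via dilithium aldolate 14 (not isolated)
Conditions: 7 (1.3 equiv), LiN(iPr)2 (2.7 equiv), THF, −78 → −20 °C; then 12 (1.0 equiv), −78 → 0 °C; AcOH
Reagents that add atoms: none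
Why: The first equivalent of LiN(iPr)2 removes the tertiary O–H and the second an α-hydrogen of the CH2CO2Me arm, giving the lithium-bridged alkoxide–(Z)-enolate 13, in which the alkoxide oxygen, C3', C2' and the enolate oxygen lie in one chelate ring (Fráter–Seebach dianion; the closest known reactions are the C-alkylation and aldol addition of malate dianions, α-benzyl malates included). The aldehyde carbon of 12 bonds to C2' on the face of the chelate opposite the C3' ester group, the face that carries CH2Ar in place of the hydrogen of the parent malate, which sets C2' (R in 15, S in 30) anti to the alkoxide centre. C3' is quaternary and cannot epimerise, so the (S) centre from step 3 is the only control element needed. The new C1' alkoxide of 14 then attacks the C3' methyl ester in a 5-exo-trig acyl transfer and expels methoxide, closing the γ-lactone 15 and making the aldol irreversible. C1' arises under kinetic control of low reliability and is drawn trans to the C2' ester; either epimer serves because C1' becomes a cation in step 10. Chemoselectivity rests on the substrate: the one free aldehyde of 12 is its only site more electrophilic than an ester, ring C is an acetal inert to amide base, 12 has no α-hydrogen, and 13 is fully formed before 12 is added. The selectivity that matters is therefore only facial at C2', and a C2' epimer would appear as a separable diastereomer of 15 or 16.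

Step 9
Reactants: 15 methyl (2S,3R,4S)-2-[2',6-bis(benzyloxy)-5'-(1,3-dioxolan-2-yl)-3',5-dimethoxybiphenyl-3-yl]-4-[4-(benzyloxy)-3-methoxybenzyl]-4-hydroxy-5-oxooxolane-3-carboxylate
Product: 16 (2S,3R,4S)-4-[2',6-bis(benzyloxy)-5'-(1,3-dioxolan-2-yl)-3',5-dimethoxybiphenyl-3-yl]-2-[4-(benzyloxy)-3-methoxybenzyl]-3-(hydroxymethyl)butane-1,2,4-triol
Conditions: LiAlH4, THF, 0 °C → rt; H2O, aq. NaOH work-up
Reagents that add atoms: none
Why: Hydride reduction takes lactone and ester to the two CH2OH groups without touching a stereocentre, the acetal or the benzyl ethers; any adduct that failed to lactonise in step 8 converges on the same tetraol.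

Step 10
Reactants: 16 (2S,3R,4S)-4-[2',6-bis(benzyloxy)-5'-(1,3-dioxolan-2-yl)-3',5-dimethoxybiphenyl-3-yl]-2-[4-(benzyloxy)-3-methoxybenzyl]-3-(hydroxymethyl)butane-1,2,4-triol
Product: 18 2',6-bis(benzyloxy)-5'-[(1S,2S,3S)-7-(benzyloxy)-3-hydroxy-2,3-bis(hydroxymethyl)-6-methoxy-1,2,3,4-tetrahydronaphthalen-1-yl]-3',5-dimethoxybiphenyl-3-carbaldehyde, via tetralin triol acetal 17 (not isolated)
Conditions: CF3CO2H (10 vol%), CH2Cl2, 0 °C → rt; then H2O, THF, rt; NaHCO3, MeOH work-up
Reagents that add atoms: water, O
Why: Acid ionises the benzylic C1'–OH (cation stabilised by the para benzyloxy group of ring D); reversible capture by a hydroxyl gives way to irreversible intramolecular Friedel–Crafts attack of ring F para to its methoxy group through a chair-like six-membered transition state with ring D and the C2' substituent equatorial, which sets C1' (S) trans to C2' whichever epimer of 16 is used; added water then hydrolyses the aryl dioxolane.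

Step 11
Reactants: 18 2',6-bis(benzyloxy)-5'-[(1S,2S,3S)-7-(benzyloxy)-3-hydroxy-2,3-bis(hydroxymethyl)-6-methoxy-1,2,3,4-tetrahydronaphthalen-1-yl]-3',5-dimethoxybiphenyl-3-carbaldehyde
Product: 19 2',6-bis(benzyloxy)-5'-[(1S,2S,3S)-7-(benzyloxy)-3-hydroxy-6-methoxy-2,3-bis(pivaloyloxymethyl)-1,2,3,4-tetrahydronaphthalen-1-yl]-3',5-dimethoxybiphenyl-3-carbaldehyde
Conditions: PivCl (2.3 equiv), pyridine, DMAP (cat.), CH2Cl2, 0 °C → rt
Reagents that add atoms: pivaloyl chloride, CC(C)(C)C(Cl)=O
Why: Acylation takes the two primary alcohols and leaves the tertiary alcohol and the aldehyde; pivalates have no α-hydrogen and are hindered, so they should be inert to the dianion of step 15 and fall to the hydride of step 16 without a separate deprotection.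

Step 12
Reactants: 20 3-(benzyloxy)-4-methoxybenzyl alcohol
Product: 21 3-(benzyloxy)-4-methoxybenzyl bromide
Conditions: PBr3, Et2O, 0 °C; used at once
Reagents that add atoms: phosphorus tribromide, BrP(Br)Br
Why: Same substitution as in step 2.

Step 13
Reactants: 2 2-[(2S,4S)-2-tert-butyl-5-oxo-1,3-dioxolan-4-yl]acetic acid; 21 3-(benzyloxy)-4-methoxybenzyl bromide
Product: 23 2-[(2S,4S)-4-[3-(benzyloxy)-4-methoxybenzyl]-2-tert-butyl-5-oxo-1,3-dioxolan-4-yl]acetic acid, via disodium enolate carboxylate 22 (not isolated)
Conditions: NaN(SiMe3)2 (2.1 equiv), THF, −78 °C; then 21, −78 → −40 °C; aq. HCl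
Reagents that add atoms: none
Why: Seebach dioxolanone alkylation as in step 3, here through the disodium dianion 22, whose more reactive enolate lets this larger batch (24 is used in excess in step 15) be alkylated without warming above −40 °C; attack is anti to the tert-butyl group whatever the cation, hence retention, and this centre becomes C4 (S) of 30.

Step 14
Reactants: 23 2-[(2S,4S)-4-[3-(benzyloxy)-4-methoxybenzyl]-2-tert-butyl-5-oxo-1,3-dioxolan-4-yl]acetic acid
Product: 24 dimethyl (S)-2-[3-(benzyloxy)-4-methoxybenzyl]-2-hydroxybutanedioate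
Conditions: H2SO4 (cat.), MeOH, reflux
Reagents that add atoms: methanol, CO
Why: Acid-catalysed methanolysis and Fischer esterification as in step 4.

Step 15
Reactants: 24 dimethyl (S)-2-[3-(benzyloxy)-4-methoxybenzyl]-2-hydroxybutanedioate; 19 2',6-bis(benzyloxy)-5'-[(1S,2S,3S)-7-(benzyloxy)-3-hydroxy-6-methoxy-2,3-bis(pivaloyloxymethyl)-1,2,3,4-tetrahydronaphthalen-1-yl]-3',5-dimethoxybiphenyl-3-carbaldehyde
Product: 27 methyl (2S,3R,4S)-2-Ar-4-[3-(benzyloxy)-4-methoxybenzyl]-4-hydroxy-5-oxooxolane-3-carboxylate in which Ar is the biphenyl-3-yl unit of 19, via dilithium alkoxide enolate 25 (not isolated), via trilithium aldolate 26 (not isolated)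
Conditions: 24 (2.5 equiv), LiN(iPr)2 (5.1 equiv), THF, −78 → −20 °C; then 19 (1.0 equiv), −78 → −10 °C; AcOH
Reagents that add atoms: none
Why: Second Fráter–Seebach-type aldol addition with 5-exo-trig lactonisation, in the same facial sense as step 8 (attack anti to the ester on the carbinol carbon), which sets C3 (R) relative to C4 (S); one equivalent of 25 is spent on the tertiary O–H of 19, the pivalates stay intact at these temperatures, and the C2 configuration is left open because step 17 resets it.

Step 16
Reactants: 27 methyl (2S,3R,4S)-2-Ar-4-[3-(benzyloxy)-4-methoxybenzyl]-4-hydroxy-5-oxooxolane-3-carboxylate in which Ar is the biphenyl-3-yl unit of 19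
Product: 28 (2S,3R,4S)-4-Ar'-2-[3-(benzyloxy)-4-methoxybenzyl]-3-(hydroxymethyl)butane-1,2,4-triol in which Ar' is the biphenyl-3-yl unit of 18 with its free tetralin triol
Conditions: LiAlH4 (excess), THF, 0 °C → rt; H2O, aq. NaOH work-up
Reagents that add atoms: none
Why: One hydride reduction converts lactone and methyl ester into the two CH2OH groups and cleaves both pivalates; no stereocentre is touched.

Step 17
Reactants: 28 (2S,3R,4S)-4-Ar'-2-[3-(benzyloxy)-4-methoxybenzyl]-3-(hydroxymethyl)butane-1,2,4-triol in which Ar' is the biphenyl-3-yl unit of 18 with its free tetralin triol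
Product: 29 tetra-O-benzyl ether of 30 with the (2S,3R,4S)-tetrahydrofuran closed
Conditions: camphorsulfonic acid (10 mol%), CH2Cl2–THF, 0 °C; Et3N quench as soon as 28 is consumed
Reagents that add atoms: none
Why: Acid-catalysed cycloetherification through the benzylic cation at C2 (the only ionisable benzylic carbinol in 28): 5-exo capture by the primary hydroxyl on C5 should outrun the six-membered Friedel–Crafts capture by ring A under weak acid at low temperature (kinetic control), the other hydroxyls could only form four-membered rings, and closure places ring C trans to the C3 CH2OH, giving C2 (S).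

Step 18
Reactants: 29 tetra-O-benzyl ether of 30 with the (2S,3R,4S)-tetrahydrofuran closed
Product: 30 CNP0252244.1
Conditions: H2 (1 atm), 10% Pd/C, EtOAc–MeOH, rt; stopped after uptake of four equivalents
Reagents that add atoms: none
Why: Hydrogenolysis of the four aryl benzyl ethers, which under neutral conditions cleave much faster than the ring benzylic ether or the diarylmethine C–H; no stereocentre is involved.

## Compound list

1 | L-malic acid, (S)-2-hydroxybutanedioic acid | OC(=O)C[C@H](O)C(=O)O | starting material
2 | 2-[(2S,4S)-2-tert-butyl-5-oxo-1,3-dioxolan-4-yl]acetic acid (cis acetal) | OC(=O)C[C@@H]1O[C@H](C(C)(C)C)OC1=O | intermediate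
3 | 4-(benzyloxy)-3-methoxybenzyl alcohol | COc1cc(CO)ccc1OCc1ccccc1 | starting material
4 | 4-(benzyloxy)-3-methoxybenzyl bromide | COc1cc(CBr)ccc1OCc1ccccc1 | intermediate
5 | dilithium enolate carboxylate of 2 | [Li+].[Li+].[O-]C(=O)CC1=C([O-])O[C@@H](C(C)(C)C)O1 | intermediate (not isolated)
6 | 2-[(2S,4S)-4-[4-(benzyloxy)-3-methoxybenzyl]-2-tert-butyl-5-oxo-1,3-dioxolan-4-yl]acetic acid | OC(=O)C[C@]1(Cc2ccc(OCc3ccccc3)c(OC)c2)O[C@H](C(C)(C)C)OC1=O | intermediate
7 | dimethyl (S)-2-[4-(benzyloxy)-3-methoxybenzyl]-2-hydroxybutanedioate | COc1cc(C[C@@](CC(=O)OC)(O)C(=O)OC)ccc1OCc1ccccc1 | intermediate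
8 | 5-bromovanillin | COc1cc(C=O)cc(Br)c1O | starting material
9 | 4-(benzyloxy)-3-bromo-5-methoxybenzaldehyde | COc1cc(C=O)cc(Br)c1OCc1ccccc1 | intermediate
10 | 2-[4-(benzyloxy)-3-bromo-5-methoxyphenyl]-1,3-dioxolane | COc1cc(C2OCCO2)cc(Br)c1OCc1ccccc1 | intermediate
11 | 2-[2-(benzyloxy)-5-(1,3-dioxolan-2-yl)-3-methoxyphenyl]-4,4,5,5-tetramethyl-1,3,2-dioxaborolane | COc1cc(C2OCCO2)cc(B2OC(C)(C)C(C)(C)O2)c1OCc1ccccc1 | intermediate (not isolated)
12 | 2',6-bis(benzyloxy)-5'-(1,3-dioxolan-2-yl)-3',5-dimethoxybiphenyl-3-carbaldehyde | O=Cc1cc(OC)c(OCc2ccccc2)c(-c2cc(C3OCCO3)cc(OC)c2OCc2ccccc2)c1 | intermediate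
13 | dilithium alkoxide (Z)-enolate of 7 | [Li+].[Li+].COC(=O)[C@]([O-])(Cc1ccc(OCc2ccccc2)c(OC)c1)/C=C(\[O-])OC | intermediate (not isolated)
14 | dilithium aldolate of 13 and 12 (open-chain diester, C1' drawn as in 15) | [Li+].[Li+].COC(=O)[C@H]([C@H]([O-])c1cc(OC)c(OCc2ccccc2)c(-c2cc(C3OCCO3)cc(OC)c2OCc2ccccc2)c1)[C@@]([O-])(Cc1ccc(OCc2ccccc2)c(OC)c1)C(=O)OC | intermediate (not isolated)
15 | methyl (2S,3R,4S)-2-[2',6-bis(benzyloxy)-5'-(1,3-dioxolan-2-yl)-3',5-dimethoxybiphenyl-3-yl]-4-[4-(benzyloxy)-3-methoxybenzyl]-4-hydroxy-5-oxooxolane-3-carboxylate (aryl trans to ester; the C2 epimer serves equally) | O=C1O[C@H](c2cc(OC)c(OCc3ccccc3)c(-c3cc(C4OCCO4)cc(OC)c3OCc3ccccc3)c2)[C@@H](C(=O)OC)[C@@]1(O)Cc1ccc(OCc2ccccc2)c(OC)c1 | intermediate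
16 | (2S,3R,4S)-4-[2',6-bis(benzyloxy)-5'-(1,3-dioxolan-2-yl)-3',5-dimethoxybiphenyl-3-yl]-2-[4-(benzyloxy)-3-methoxybenzyl]-3-(hydroxymethyl)butane-1,2,4-triol | OC[C@H]([C@H](O)c1cc(OC)c(OCc2ccccc2)c(-c2cc(C3OCCO3)cc(OC)c2OCc2ccccc2)c1)[C@@](O)(Cc1ccc(OCc2ccccc2)c(OC)c1)CO | intermediate
17 | 2-{2',6-bis(benzyloxy)-5'-[(1S,2S,3S)-7-(benzyloxy)-3-hydroxy-2,3-bis(hydroxymethyl)-6-methoxy-1,2,3,4-tetrahydronaphthalen-1-yl]-3',5-dimethoxybiphenyl-3-yl}-1,3-dioxolane | COc1cc(C2OCCO2)cc(-c2cc([C@H]3c4cc(OCc5ccccc5)c(OC)cc4C[C@@](O)(CO)[C@@H]3CO)cc(OC)c2OCc2ccccc2)c1OCc1ccccc1 | intermediate (not isolated)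
18 | 2',6-bis(benzyloxy)-5'-[(1S,2S,3S)-7-(benzyloxy)-3-hydroxy-2,3-bis(hydroxymethyl)-6-methoxy-1,2,3,4-tetrahydronaphthalen-1-yl]-3',5-dimethoxybiphenyl-3-carbaldehyde | COc1cc(C=O)cc(-c2cc([C@H]3c4cc(OCc5ccccc5)c(OC)cc4C[C@@](O)(CO)[C@@H]3CO)cc(OC)c2OCc2ccccc2)c1OCc1ccccc1 | intermediate
19 | dipivalate of 18 at the two CH2OH groups | COc1cc(C=O)cc(-c2cc([C@H]3c4cc(OCc5ccccc5)c(OC)cc4C[C@@](O)(COC(=O)C(C)(C)C)[C@@H]3COC(=O)C(C)(C)C)cc(OC)c2OCc2ccccc2)c1OCc1ccccc1 | intermediate
20 | 3-(benzyloxy)-4-methoxybenzyl alcohol | COc1ccc(CO)cc1OCc1ccccc1 | starting material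
21 | 3-(benzyloxy)-4-methoxybenzyl bromide | COc1ccc(CBr)cc1OCc1ccccc1 | intermediate
22 | disodium enolate carboxylate of 2 | [Na+].[Na+].[O-]C(=O)CC1=C([O-])O[C@@H](C(C)(C)C)O1 | intermediate (not isolated)
23 | 2-[(2S,4S)-4-[3-(benzyloxy)-4-methoxybenzyl]-2-tert-butyl-5-oxo-1,3-dioxolan-4-yl]acetic acid | OC(=O)C[C@]1(Cc2ccc(OC)c(OCc3ccccc3)c2)O[C@H](C(C)(C)C)OC1=O | intermediate
24 | dimethyl (S)-2-[3-(benzyloxy)-4-methoxybenzyl]-2-hydroxybutanedioate | COc1ccc(C[C@@](CC(=O)OC)(O)C(=O)OC)cc1OCc1ccccc1 | intermediate
25 | dilithium alkoxide (Z)-enolate of 24 | [Li+].[Li+].COC(=O)[C@]([O-])(Cc1ccc(OC)c(OCc2ccccc2)c1)/C=C(\[O-])OC | intermediate (not isolated)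
26 | trilithium aldolate of 25 and 19 (tetralin tertiary alkoxide included) | [Li+].[Li+].[Li+].COC(=O)[C@H]([C@H]([O-])c1cc(OC)c(OCc2ccccc2)c(-c2cc([C@H]3c4cc(OCc5ccccc5)c(OC)cc4C[C@@]([O-])(COC(=O)C(C)(C)C)[C@@H]3COC(=O)C(C)(C)C)cc(OC)c2OCc2ccccc2)c1)[C@@]([O-])(Cc1ccc(OC)c(OCc2ccccc2)c1)C(=O)OC | intermediate (not isolated)
27 | methyl (2S,3R,4S)-2-Ar-4-[3-(benzyloxy)-4-methoxybenzyl]-4-hydroxy-5-oxooxolane-3-carboxylate, Ar = biphenyl-3-yl unit of 19 (the C2 epimer serves equally) | O=C1O[C@H](c2cc(OC)c(OCc3ccccc3)c(-c3cc([C@H]4c5cc(OCc6ccccc6)c(OC)cc5C[C@@](O)(COC(=O)C(C)(C)C)[C@@H]4COC(=O)C(C)(C)C)cc(OC)c3OCc3ccccc3)c2)[C@@H](C(=O)OC)[C@@]1(O)Cc1ccc(OC)c(OCc2ccccc2)c1 | intermediate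
28 | (2S,3R,4S)-4-Ar'-2-[3-(benzyloxy)-4-methoxybenzyl]-3-(hydroxymethyl)butane-1,2,4-triol, Ar' = biphenyl-3-yl unit of 18 (heptaol) | OC[C@H]([C@H](O)c1cc(OC)c(OCc2ccccc2)c(-c2cc([C@H]3c4cc(OCc5ccccc5)c(OC)cc4C[C@@](O)(CO)[C@@H]3CO)cc(OC)c2OCc2ccccc2)c1)[C@@](O)(Cc1ccc(OC)c(OCc2ccccc2)c1)CO | intermediate
29 | tetra-O-benzyl ether of 30 (all four phenols benzylated) | COc1ccc(C[C@@]2(O)CO[C@H](c3cc(OC)c(OCc4ccccc4)c(-c4cc([C@H]5c6cc(OCc7ccccc7)c(OC)cc6C[C@@](O)(CO)[C@@H]5CO)cc(OC)c4OCc4ccccc4)c3)[C@H]2CO)cc1OCc1ccccc1 | intermediate
30 | CNP0252244.1 | COc1ccc(C[C@@]2(O)CO[C@H](c3cc(OC)c(O)c(-c4cc([C@H]5c6cc(O)c(OC)cc6C[C@@](O)(CO)[C@@H]5CO)cc(OC)c4O)c3)[C@H]2CO)cc1O | target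

Total: 18 steps. Longest linear sequence: 11 steps (8 → 9 → 10 → 12 → 15 → 16 → 18 → 19 → 27 → 28 → 29 → 30; the branch from 1 through 2, 6 and 7 is equally long).

Least certain steps:

Step 8 (key step). The most likely failure is erosion of facial selectivity at C2'. The carbinol carbon of the chelate is flanked by CO2Me and CH2Ar instead of CO2Me and H, so the energy gap between the two faces is smaller than in the parent malate. Cleavage of the hindered aldolate back to its components before it lactonises could add to this. The fallback sets out from 6 and 12 and returns at 16. The side-chain acid of 6 would be coupled (PivCl, Et3N, then LiCl and (S)-4-benzyl-1,3-oxazolidin-2-one) to the N-acyl oxazolidinone F1. Enolisation with Bu2BOTf and iPr2NEt (CH2Cl2, −78 °C) and addition to 12 in an Evans syn-aldol reaction would give the adduct F2. Here the auxiliary, not the crowded carbinol centre, fixes C2', and the (S)-benzyl auxiliary delivers the arrangement of 15. LiBH4 (THF–MeOH) would then reduce the imide and the dioxolanone carbonyl of F2 to the two CH2OH groups and so give 16.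

Step 15. The likely failures are quenching of the dianion by the tertiary hydroxyl of 19, sluggish addition to a large aldehyde, and the same facial question as in step 8. The fallback sets out from 23 and 19 and returns at 28. Acid 23 would be converted, as described for step 8, into the N-acyl oxazolidinone F3. Its boron-mediated Evans syn-aldol reaction with 19 would give the adduct F4; such an enolate is too weakly basic to be consumed by the free hydroxyl. LiAlH4 would then reduce imide, dioxolanone and both pivalates of F4 to give 28.

Step 17. The likely failure is capture of the benzylic cation by ring A (para to its benzyloxy group) in place of the hydroxyl, or re-ionisation of the product on prolonged exposure, either of which would lead to a second tetralin. The fallback sets out from 24 and returns at 30. NBS in MeCN would brominate ring A of 24 para to the benzyloxy group, the very carbon that would attack, to give the bromo malate F5. The operations of steps 15 to 17 (LiAlH4 at 0 °C) would then give the bromo lactone F6, the bromo heptaol F7 and the bromo tetrahydrofuran F8. With the para position blocked only the hindered position between CH2 and OBn is left for carbon capture. H2 over Pd/C with Et3N would finally remove bromine and the benzyl groups together and give 30.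

Step 10. The likely failures are stalling at the reversibly formed cyclic ether, partial loss of aryl benzyl ethers in the strong acid, and condensation of the liberated aldehyde. The fallback sets out from 16 and returns at 19. Excess PivCl with pyridine and DMAP would give the tripivalate F9 (benzylic and both primary hydroxyls acylated). BF3·OEt2 in CH2Cl2 at low temperature would ionise the benzylic pivalate; with no free primary hydroxyl the ether manifold is shut and only ring F can capture the cation. Aqueous acid work-up would hydrolyse the acetal and deliver 19 directly.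

Step 18. The likely failure is over-reduction, that is hydrogenolysis of the benzylic C2–O1 bond once the phenols are free. The fallback sets out from 28 and returns at 30. The four benzyl ethers would be hydrogenolysed on 28, where the benzylic oxygen is a secondary alcohol and not a ring ether, to give the tetraphenol F10. The ring would be closed last by gentle warming of F10 in a weakly acidic aqueous–organic medium; the para-hydroxybenzylic alcohol would react through its quinone methide and the primary hydroxyl would add in a 5-exo sense.

## Further compounds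

F1 | step 8 | (S)-4-benzyl-3-{2-[(2S,4S)-4-[4-(benzyloxy)-3-methoxybenzyl]-2-tert-butyl-5-oxo-1,3-dioxolan-4-yl]acetyl}-1,3-oxazolidin-2-one | O=C1OC[C@H](Cc2ccccc2)N1C(=O)C[C@]1(Cc2ccc(OCc3ccccc3)c(OC)c2)O[C@H](C(C)(C)C)OC1=O
F2 | step 8 | Evans syn-aldol adduct of F1 and 12 (secondary benzylic alcohol, imide and dioxolanone intact) | O=C1OC[C@H](Cc2ccccc2)N1C(=O)[C@H]([C@H](O)c1cc(OC)c(OCc2ccccc2)c(-c2cc(C3OCCO3)cc(OC)c2OCc2ccccc2)c1)[C@]1(Cc2ccc(OCc3ccccc3)c(OC)c2)O[C@H](C(C)(C)C)OC1=O
F3 | step 15 | (S)-4-benzyl-3-{2-[(2S,4S)-4-[3-(benzyloxy)-4-methoxybenzyl]-2-tert-butyl-5-oxo-1,3-dioxolan-4-yl]acetyl}-1,3-oxazolidin-2-one | O=C1OC[C@H](Cc2ccccc2)N1C(=O)C[C@]1(Cc2ccc(OC)c(OCc3ccccc3)c2)O[C@H](C(C)(C)C)OC1=O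
F4 | step 15 | Evans syn-aldol adduct of F3 and 19 | O=C1OC[C@H](Cc2ccccc2)N1C(=O)[C@H]([C@H](O)c1cc(OC)c(OCc2ccccc2)c(-c2cc([C@H]3c4cc(OCc5ccccc5)c(OC)cc4C[C@@](O)(COC(=O)C(C)(C)C)[C@@H]3COC(=O)C(C)(C)C)cc(OC)c2OCc2ccccc2)c1)[C@]1(Cc2ccc(OC)c(OCc3ccccc3)c2)O[C@H](C(C)(C)C)OC1=O
F5 | step 17 | dimethyl (S)-2-[5-(benzyloxy)-2-bromo-4-methoxybenzyl]-2-hydroxybutanedioate | COc1cc(Br)c(C[C@@](CC(=O)OC)(O)C(=O)OC)cc1OCc1ccccc1
F6 | step 17 | bromo analogue of 27 (bromine on ring A para to the benzyloxy group) | O=C1O[C@H](c2cc(OC)c(OCc3ccccc3)c(-c3cc([C@H]4c5cc(OCc6ccccc6)c(OC)cc5C[C@@](O)(COC(=O)C(C)(C)C)[C@@H]4COC(=O)C(C)(C)C)cc(OC)c3OCc3ccccc3)c2)[C@@H](C(=O)OC)[C@@]1(O)Cc1cc(OCc2ccccc2)c(OC)cc1Br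
F7 | step 17 | bromo analogue of 28 | OC[C@H]([C@H](O)c1cc(OC)c(OCc2ccccc2)c(-c2cc([C@H]3c4cc(OCc5ccccc5)c(OC)cc4C[C@@](O)(CO)[C@@H]3CO)cc(OC)c2OCc2ccccc2)c1)[C@@](O)(Cc1cc(OCc2ccccc2)c(OC)cc1Br)CO
F8 | step 17 | bromo analogue of 29 | COc1cc(Br)c(C[C@@]2(O)CO[C@H](c3cc(OC)c(OCc4ccccc4)c(-c4cc([C@H]5c6cc(OCc7ccccc7)c(OC)cc6C[C@@](O)(CO)[C@@H]5CO)cc(OC)c4OCc4ccccc4)c3)[C@H]2CO)cc1OCc1ccccc1
F9 | step 10 | tripivalate of 16 (benzylic and both primary hydroxyls acylated, tertiary hydroxyl free) | CC(C)(C)C(=O)OC[C@H]([C@H](OC(=O)C(C)(C)C)c1cc(OC)c(OCc2ccccc2)c(-c2cc(C3OCCO3)cc(OC)c2OCc2ccccc2)c1)[C@@](O)(Cc1ccc(OCc2ccccc2)c(OC)c1)COC(=O)C(C)(C)C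
F10 | step 18 | fully debenzylated 28 (tetraphenol heptaol) | OC[C@H]([C@H](O)c1cc(OC)c(O)c(-c2cc([C@H]3c4cc(O)c(OC)cc4C[C@@](O)(CO)[C@@H]3CO)cc(OC)c2O)c1)[C@@](O)(Cc1ccc(OC)c(O)c1)CO
A1 | alternative 1 | 30 with the ring A phenol as its acetate | COc1ccc(C[C@@]2(O)CO[C@H](c3cc(OC)c(O)c(-c4cc([C@H]5c6cc(O)c(OC)cc6C[C@@](O)(CO)[C@@H]5CO)cc(OC)c4O)c3)[C@H]2CO)cc1OC(C)=O
A2 | alternative 1 | biaryl-linked dimer of two olivil-type tetrahydrofurans, one with a vanillyl group, the other with an O-acetylisovanillyl group | COc1ccc(C[C@@]2(O)CO[C@H](c3cc(OC)c(O)c(-c4cc([C@H]5OC[C@](O)(Cc6ccc(O)c(OC)c6)[C@@H]5CO)cc(OC)c4O)c3)[C@H]2CO)cc1OC(C)=O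
A3 | alternative 2 | 1-hydroxy-2,6-diaryl-3,7-dioxabicyclo[3.3.0]octane with acetylated phenols and a methyl ester on ring D | O[C@]12CO[C@H](c3cc(OC)c(OC(C)=O)c(-c4cc(C(=O)OC)cc(OC)c4OC(C)=O)c3)[C@H]1CO[C@@H]2c1ccc(OC)c(OC(C)=O)c1
A4 | alternative 2 | 2-aryl-3-{[(3-acetoxy-4-methoxybenzyl)oxy]methyl}oxolan-4-one (2,3-trans) | O=C1CO[C@H](c2cc(OC)c(OC(C)=O)c(-c3cc(C(=O)OC)cc(OC)c3OC(C)=O)c2)[C@H]1COCc1ccc(OC)c(OC(C)=O)c1
A5 | alternative 3 | methyl 1-aryl-3-hydroxy-3-(benzyloxymethyl)tetralin-2-carboxylate | COC(=O)[C@@H]1[C@@H](c2cc(OC)c(OCc3ccccc3)c(-c3cc(C4OCCO4)cc(OC)c3OCc3ccccc3)c2)c2cc(OCc3ccccc3)c(OC)cc2C[C@@]1(O)COCc1ccccc1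
A6 | alternative 3 | methyl 2-bromo-3,3-diarylpropanoate whose ring F carries an ortho 3-(benzyloxy)-2-oxopropyl chain (bromide centre undefined) | COC(=O)C(Br)[C@@H](c1cc(OC)c(OCc2ccccc2)c(-c2cc(C3OCCO3)cc(OC)c2OCc2ccccc2)c1)c1cc(OCc2ccccc2)c(OC)cc1CC(=O)COCc1ccccc1
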